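The constants used here are made up; the result is computed.

The constants below set two clocks: partner decomposes on its own with 0.014 s⁻¹, a half-life of 0.83 min in dusk, and second catalyst destroys target with 0.86 M⁻¹ s⁻¹.

    substrate + free catalyst → free catalyst + open intermediate (k1 = 250 M⁻¹ s⁻¹, Ea1 = 44.0 kJ mol⁻¹)
    second catalyst + open intermediate ⇌ catalyst intermediate (K2 = 0.018 M⁻¹, k2 = 20 M⁻¹ s⁻¹, Ea2 = 56.0 kJ mol⁻¹, ΔH2 = −13.0 kJ mol⁻¹)
    partner + catalyst intermediate → second catalyst + target (k3 = 540 M⁻¹ s⁻¹, Ea3 = 45.0 kJ mol⁻¹)
    second catalyst + target → spent catalyst (k4 = 0.86 M⁻¹ s⁻¹, Ea4 = 55.0 kJ mol⁻¹)
    partner → decomposed reagent (k5 = 0.014 s⁻¹, Ea5 = 81.0 kJ mol⁻¹)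
    (constants at 35 °C)

| flask | substrate | partner | free catalyst | second catalyst | time | remark | temperature |
|---|---|---|---|---|---|---|---|
| midnight | 0.10 M | 1.50 equiv (fed, over 6.0 min) | 0.05 mol% | 18 mol% | 10 min | the addition at 5 °C, then warmed to 35 °C; the feed brings no volume worth counting |  |
| autumn | 0.10 M (fed, over 6.0 min) | 1.50 equiv | 0.05 mol% | 18 mol% | 10 min | all else is in the flask from the start; the feed brings no volume worth counting | 35 °C |
| winter | 0.10 M | 1.50 equiv (fed, over 6.0 min) | 0.05 mol% | 18 mol% | 10 min | all else is in the flask from the start; the feed brings no volume worth counting | 35 °C |
| dusk | 0.10 M | 1.50 equiv | 0.05 mol% | 18 mol% | 10 min | everything together at the start | 35 °C |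

- at 35 °C the constants are as listed, elsewhere as the activation energies and enthalpies make them

* the flask with the highest amount of target, in percent of the substrate charged ("all alike" if they lie within 1.5 percentage points) (midnight / autumn / winter / dusk / all alike)
* final target, as a percentage of the substrate charged, in midnight
* final target, as a percentage of the substrate charged, in autumn
* final target, as a percentage of the substrate charged, in winter
* final target, as a percentage of the substrate charged, in dusk

As a first answer, suppose that target, once made, stays. Now put that answer back in. At its charged concentration, second catalyst gives target a lifetime of 64.6 s, which is shorter than the 10 min of the run, so the supposition fails while second catalyst stands near its charge. Each second catalyst lost to step 4 takes one target with it and becomes spent catalyst. The second answer is therefore final target = target made − toll paid, where the toll, the share of the substrate charge that second catalyst can remove as target, is 18.0 %. Second catalyst also carries the making, since it forms the catalyst intermediate, so the toll is paid while target is being made.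

The recipes can now be read row against row. The second-catalyst column does not change, so the toll stands at 18.0 % in each flask, and my order of final target is the order of target made.

- **Dusk:** substrate opens with a lifetime of 80.0 s, a little longer than the 71.4 s lifetime of partner against decomposition, so partner is lost while open intermediate builds.
- **Autumn:** the substrate feed lasts 7.27 partner half-lives, which is worse still, and I expect the target made to fall short of the toll.
- **Winter:** the partner feed spans 4.5 substrate lifetimes, so later partner meets open intermediate already formed.
- **Midnight:** this is winter's feed run at 5 °C and then warmed, and decomposition has the steeper activation energy, so during the addition cold spares partner more than it slows opening.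

My order is midnight, winter, dusk, autumn.

The forecast names midnight and gives 20 % for midnight, 12.6 % for winter, 10 % for dusk and 0.4 % for autumn. Its ground: “Target kills the second catalyst, so final target ≈ total made − 18 mM”.

The simulation gives 20.2 % in midnight, 13.0 % in winter, 9.25 % in dusk and 0.169 % in autumn, each inside the forecast's range. Midnight's answer has moved by 5 points at 0.0835 M or 0.119 M of substrate, with equivalents, loadings and time held, while the forecast's range for midnight reaches 4 percentage points above its 20 %. In midnight, spent catalyst stands at 98.9 % after 10.0 min, so the toll paid is 17.8 % and target made is 38.0 %. The neighbour at 0.40 M of substrate holds the same loading and shows 100 % spent catalyst, so its 47.5 % of target plus the toll of 18.0 % makes 65.5 %, beside 34.5 % of open intermediate.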